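It is easy to take the flattening at the end of a run for its end, and I nearly did. The reagent stood at 95.0 % of the starting material, so as limiting reagent its charge fell short of the starting material by 5.00 %, and beta's last reading of 9 % was still above that. What I needed next was the pace of the approach, so I compared the earlier runs at equal levels.

| flask | starting material | reagent | initiator | remark | time |
|---|---|---|---|---|---|
| beta | 10 mM | 9.5 mM | 0.70 mM | run made earlier |  |
| alpha | 10 mM | 9.5 mM | 1.1 mM | run made earlier |  |
| flask | 10 mM | 9.50 mM | 0.50 mM |  | 6.0 min |

| run | time / min | starting material / % | product / % |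
|---|---|---|---|
| beta | 0.250 | 80 | 21 |
| beta | 0.667 | 57 | 45 |
| beta | 1.33 | 36 | 69 |
| beta | 2.00 | 24 | 76 |
| beta | 3.00 | 15 | 87 |
| beta | 4.00 | 11 | 90 |
| beta | 5.00 | 9 | 90 |
| alpha | 0.250 | 75 | 24 |
| alpha | 0.667 | 51 | 50 |
| alpha | 1.33 | 25 | 72 |
| alpha | 2.00 | 16 | 85 |
| alpha | 3.00 | 13 | 88 |
| alpha | 4.00 | 9 | 92 |
| alpha | 5.00 | 7 | 92 |

(scatter of a reading: 1.5 percentage points)

1. amount of starting material in percent of the starting material charged, at 40 s, 2.0 min, 4.0 min and 6.0 min

Beta at 5.00 min and alpha at 4.00 min both read 9 %, a ratio of times of 1.25, and the square root of the ratio of their initiator charges gave 1.25. So I defined the clock factor as the minutes of beta that pass in one minute of a flask with beta's charges of starting material and reagent, the square root of its initiator charge over beta's, which for the new flask was 0.845.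

My note for whoever took over the bench said this. The flask held starting material, slightly less reagent, and initiator at 0.50 mM. I expected it to lie between beta's 80 % and 57 % at 40 s, between 36 % and 24 % at 2.0 min, and between 15 % and 11 % at 4.0 min. At 6.0 min it would stand where beta stood at 5.07 min, so near 9 %. Nobody was to add initiator, since alpha, with the larger charge, read 25 % at 1.33 min against beta's 36 %.

The forecast, holding that “the rate goes as the square root of initiator”, gave 62 %, 29 %, 14 % and 10 %, its last value a little above my 9 %.

The flask gave 61.4 %, 26.2 %, 12.5 % and 8.76 %.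

    starting material + second chain carrier → by-product + first chain carrier (k = 1.32 × 10⁶ M⁻¹ s⁻¹)
    crystals ⇌ by-product, rate k2*(cs2 - [by-product]) while solid is left; crystals form when [by-product] > cs2 (solubility = 5.70 mM, k = 0.310 s⁻¹)
    initiator → 2 initiating radical (k = 8.98 × 10⁻⁵ s⁻¹)
    reagent + first chain carrier ⇌ product + second chain carrier (K = 2.67, k = 6.11 × 10⁶ M⁻¹ s⁻¹)
    starting material + initiating radical → capped initiator + first chain carrier (k = 1.49 × 10⁷ M⁻¹ s⁻¹)
    2 second chain carrier → ended chains B (k = 5.00 × 10⁸ M⁻¹ s⁻¹)
    2 first chain carrier → ended chains A (k = 2.00 × 10⁸ M⁻¹ s⁻¹)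

At 6.0 min the flask still held 97 % of its initiator, more than the 8.8 % of its starting material. Dividing the two clock factors put the flask's 2.0 min, where it stood at 26.2 %, at 1.35 min on alpha's clock, and alpha's reading at 1.33 min was 25 %.

All runs were generated by integration from invented constants, and the scatter is random.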